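The earlier runs and the new flask stem from a simulated flask for substances that don't exist; noise was put on by code.

| flask | starting material | temperature | remark | time |
|---|---|---|---|---|
| ochre | 0.029 M | 0 °C | run made earlier |  |
| red | 0.044 M | 30 °C | run made earlier |  |
| Sunday's | 0.059 M | 55 °C |  | 2.5 h |
| Wednesday's | 0.059 M |  | at 5 °C until 2.0 h, from then on at 55 °C | 2.5 h |
| Tuesday's | 0.059 M | 30 °C |  | 2.5 h |
| Thursday's | 0.059 M | 5 °C |  | 2.5 h |

| run | time / h | target / % | starting material / % |
|---|---|---|---|
| ochre | 3.00 | 24 | 57 |
| ochre | 6.00 | 23 | 40 |
| ochre | 10.0 | 18 | 34 |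
| ochre | 20.0 | 6 | 19 |
| ochre | 40.0 | 2 | 13 |
| red | 1.50 | 3 | 20 |
| red | 3.00 | 0 | 13 |
| red | 5.00 | 0 | 7 |
| red | 6.00 | 2 | 6 |
| red | 8.00 | 0 | 5 |

(scatter of a reading: 1.5 percentage points)

- percentages count the starting material that a species holds: one target counts as two

- the flask that comes out highest in amount of target, in percent of the starting material charged, or "all alike" when all lie within 1.5 percentage points (Sunday's / Wednesday's / Tuesday's / Thursday's / all alike)
- target at the end, in percent of the starting material charged, Sunday's
- target at the end, in percent of the starting material charged, Wednesday's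
- target at the end, in percent of the starting material charged, Tuesday's
- target at the end, in percent of the starting material charged, Thursday's

A small charge of starting material, the ochre run at 0 °C, lost it slower and slower, and one over the fraction left climbed roughly steadily with time, as in a second-order loss. Its first and fourth readings gave me a constant of 7.12 L mol⁻¹ h⁻¹; the red run at 30 °C gave 58.9 L mol⁻¹ h⁻¹, so the activation energy read 48.5 kJ mol⁻¹.

Folding charge, time and temperature together gave 1.54 for Thursday's flask: this is the reach, rate constant times c(starting material) times time, a Damköhler number. It says how far a flask has gone: in a second-order loss the fraction left is one over one plus the reach. Tuesday's reach was 8.69, Wednesday's, summed over its two stages, 8.76, and Sunday's 37.7.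

So Thursday's flask should keep 39.4%, close to the ochre reading of 40%, where target stood at 23%; I took that reading as my figure for Thursday's target. Tuesday's flask should keep 10.3% and Wednesday's 10.2%, both between red readings of 13% and 7%, each with target 0%. Sunday's 2.59% lay below the last red reading.

Was one number enough? I tested it on target. The ochre run at 19% left held 6% target, the red run at 20% left held 3%, a gap of 3 percentage points against a scatter of 1.5 points.

The forecast named Thursday's, with 27% (“integrating gives about 27%”), above my reading, then 1% for Tuesday's, 0.5% for Wednesday's and 0.1% for Sunday's.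

Thursday's came out highest, with 24.4% target, against 0.607% in Tuesday's, 0.186% in Wednesday's and 0.0120% in Sunday's.

    2 starting material ⇌ target (K = 42.5 L mol⁻¹, k = 6.76 L mol⁻¹ h⁻¹, Ea = 51.0 kJ mol⁻¹, ΔH = −37.0 kJ mol⁻¹)
    starting material + target → side product (k = 9.00 L mol⁻¹ h⁻¹, Ea = 60.0 kJ mol⁻¹)
    target → over-reaction product (k = 0.260 h⁻¹, Ea = 88.0 kJ mol⁻¹)
    (constants at 5 °C)

Thursday's flask held 34.6% starting material at the end, where its reach had given 39.4%. Sunday's neighbour, charged with 0.024 M, has its reach scaled down with the charge to 15.3, which gives 6.13% left; it kept 6.4% starting material and 0.0275% target.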